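All runs are calculated with made-up constants, noise included.

I decided to reckon the beta flask backward from its end state, and to ask of each number what it could do to that end.

| flask | E | Q | time |
|---|---|---|---|
| eta | 150 mM | 0.750 mM |  |
| theta | 90.0 mM | 0.750 mM |  |
| delta | 75.0 mM | 0.750 mM |  |
| epsilon | 150 mM | 1.50 mM |  |
| beta | 33.0 mM | 0.750 mM | 49 min |

- eta run (time / min: [G] / mM): 8.2: 20.6; 16: 29.3; 24: 34.7; 33: 36.9; 41: 36.7; 49: 38.1
- theta run (time / min: [G] / mM): 8.2: 16.8; 16: 25.3; 24: 31.2; 33: 35.7; 41: 36.4; 49: 37.6
- delta run (time / min: [G] / mM): 8.2: 15.2; 16: 23.9; 24: 29.8; 33: 33.6; 41: 35.1; 49: 36.6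
- epsilon run (time / min: [G] / mM): 8.2: 36.6; 16: 56.7; 24: 65.9; 33: 71.2; 41: 74.5; 49: 76.4

(standard deviation of a reading: 0.8 mM)

- Overall: E -> G, with Q as catalyst.
- Constant volume, constant temperature.
- A reading of a species includes what of it is bound.
- An order is taken over about fifteen percent of the charge, up and down.

1. reaction order in [Q] at the outset, round the charge of the eta run, defined at two percent of the E turned into G
2. reaction order in [E] at the outset, round the charge of the eta run, defined at two percent of the E turned into G (one fixed amount of G, the same in the runs compared)
3. G in the beta run at 49 min, as a share of the E charged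

The number to know well was the budget of the catalyst: the amount of G made per amount of Q charged before the Q is lost, the usual turnover number. I read it from the last reading of the eta flask:

budget = 38.1 mM / 0.750 mM = 50.8

The epsilon flask, with twice the Q, read 50.9. Going from 150 mM of E in the eta flask to 90.0 mM in the theta flask moved the last reading from 38.1 mM to 37.6 mM, a shift less than the scatter of one reading.

Next came the scatter. For the beta flask I reckoned:

ceiling = 50.8 × 0.750 mM = 38.1 mM

That stands 5.10 mM above the E charged, and an error of 0.8 mM does not reverse the order. So I took E as the limiting reagent of the end state, with the reckoned ceiling at 115 % of the charge.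

Last came the rate. With half the E, the delta flask's first reading was 0.738 of the eta flask's. Full conversion in the beta flask leaves 13.4 % of its budget, so I expected a slow last stretch, but I put no figure on it.

The forecast did: 78 % for the beta flask, with orders of 1.07 in Q and 0.39 in E, on the ground that “Q dies after about 51 turnovers, with loss tied to turnover”.

The flask gave 85.9 %, which is 7.9 percentage points above the forecast. The order in Q was 1.1, within the tolerance, and the order in E was 0.30, lower than forecast.

    Q + E ⇌ QE, settled at all times (22.10 L mol⁻¹)
    QE → G + Q (8.520 min⁻¹)
    2 E ⇌ E2, settled at all times (25.20 L mol⁻¹)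
    QE → Lx + E (0.1596 min⁻¹)

The beta flask made 28.3 mM by the asked time, 74.3 % of its budget. The path from QE to Lx + E holds the beta flask short of full conversion: the beta run without that path reached 99.3 % against 85.9 %, and the path accounts for 95 % of what is missing. In the delta flask the budget comes to 50.8 % of the charge, so half of the charge lies close under the ceiling, and G took 10.6 min to reach a quarter of the charge but 52.6 min to reach half.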